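All constants were chosen freely; the result is computed.

You have a small charge of E, and the question is how much J is left after 20 s under three doses of D.

| flask | E | D | time |
|---|---|---|---|
| delta | 0.50 mM | 1.20 equiv | 20 s |
| zeta | 0.50 mM | 2.50 equiv | 20 s |
| theta | 0.50 mM | 5.00 equiv | 20 s |

    E + D → J + L (k1 = 260 M⁻¹ s⁻¹)
    E + D → G + L (k2 = 170 M⁻¹ s⁻¹)
    D + J → Z + L (k3 = 510 M⁻¹ s⁻¹)
    D + G → Z + L (k4 = 96 M⁻¹ s⁻¹)
    E → Q (k5 = 2.6 × 10⁻⁴ s⁻¹)
    J → X (k6 = 0.086 s⁻¹)

- "hardly changes" means that all values lie within two and a half points (for a concentration: within two and a half percent of the largest)
- run time (delta): 20 s

1. amount of J at the end, in percent of the E charged for delta, zeta, theta, in this order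
2. how that number moves from the first to the last of them (hardly changes / falls, then rises / rises all the way / rises, then falls / falls all the way)

J is made from E by D and lost to D, and it also drains to X without any D. Suppose J and E fall together late in the run. Then J's net rate equals J times E's fractional rate, time drops out, and J over E becomes a fixed tail ratio, what decay chains call transient equilibrium; J's net rate is not set to zero here, as it would be in a quasi-steady ratio. Count D in E charges and the tail ratio is 3.25 times D over D plus 2.15. That last figure is the balance level of D, the amount of D in E charges at which the drain to X equals the excess of J's loss to D over E's loss to D.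

But does J have time to settle? With one E charge of D, J lives 2.93 s, shorter than the run, so it should.

The ratio still needs E, and E needs D. Each E takes up at most two D, so theta holds at least 3.00 E charges of D. That leaves at most <0.001% of E, and the ratio there, 1.89, puts J near <0.001%.

The same floor in zeta is 0.500, which allows E up to 11.6%. That is too loose, since D starts far above the floor and every G or X holds a D back. So I guess one E charge as the mean, which gives E 1.36%, a ratio of 1.03, and J about 1.40%.

Delta resists this: its 1.20 E charges of D stand below the two that each E can take up, and that gives me no floor for D to put in the ratio. I put no figure on it, but E can stall there with J beside it, so I expect the row to fall all the way.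

The forecast gives 6%, 0.8% and <0.001%, falls all the way, lower than my zeta figure, on the ground that “it only shadows whatever E remains”.

The simulation gives 6.05%, 0.693% and 0%: falls all the way. In zeta, E went on reacting with D down to 0.750% at 20.0 s, less than my 1.36%, and J followed it with D at 32% of its own charge, which is 0.805 E charges, where the tail ratio is 0.886 and J over E reads 0.924. In theta, at 10.0 s, D stood at 62.9% of its own charge, or 3.15 E charges, where the tail ratio is 1.93 and J over E reads 1.76.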